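**Plan**

1. The target is traced back, through hydrolysis of the two quinone methyl ethers and oxidation with tetravalent cerium, to biaryl hydroquinone 21. Ring A of 21 is then cut at two bonds: C(O, next to C–CH3)–C(ring B) and C(O, next to C–OMe)–C(arylethyl).
2. Enabling feature: in ring A the two para carbonyl carbons are bridged on one side by the C(OH)=C(CH3) pair, which is the four-carbon unit of a squarate-derived cyclobutenone. On the other side they are bridged by the C(arylethyl)=C(ring B) pair, which is an alkene. Ring A is therefore the ring expansion product of a 4-alkenyl-4-hydroxycyclobutenone.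
3. Forward: ring B is made first by the same ring expansion with a simple vinyllithium, then methylated and iodinated. A Sonogashira coupling attaches the four-carbon chain, and hydrozirconation/iodination gives the vinyl iodide.
4. The vinyllithium from that iodide adds to the cyclobutenedione, and thermolysis closes ring A last, around the existing aryl–C bond. The tetra-ortho-substituted biaryl bond is thus never made by a coupling.
5. Stereochemistry: the target has no stereocentre. The E alkene geometry comes from syn-hydrozirconation and is consumed in the ring closure. The carbinol centres of 6 and 18 are racemic and are destroyed.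

Key step: step 9

Remarks: the biaryl axis carries no descriptor in the target, so no axial control is attempted. 2-Bromo-4-phenylbut-1-ene (4) and 3-(2-methoxyphenyl)propanal (12) are taken as catalogue compounds.

**Step 1**
Reactants: 1 dimethyl squarate
Product: 3 3-methoxy-4-methylcyclobut-3-ene-1,2-dione, via hydroxycyclobutenone 2 (not isolated)
Conditions: MeLi, THF, −78 °C; then conc. HCl, CH2Cl2, 0 °C to rt
Reagents that add atoms: methyllithium, [Li]C; water, O
Why: 1,2-addition of MeLi to one carbonyl, then acid-promoted allylic transposition and hydrolysis with loss of methanol, is the standard squarate route to 3-alkoxy-4-alkylcyclobutenediones.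

**Step 2**
Reactants: 4 2-bromo-4-phenylbut-1-ene; 3 3-methoxy-4-methylcyclobut-3-ene-1,2-dione
Product: 6 4-hydroxy-3-methoxy-2-methyl-4-(4-phenylbut-1-en-2-yl)cyclobut-2-en-1-one (racemic), via vinyllithium 5 (not isolated)
Conditions: 4, t-BuLi (2 equiv), THF, −78 °C; then 3, −78 °C; aq. NH4Cl
Reagents that add atoms: none
Why: Br/Li exchange gives the vinyllithium, which should undergo 1,2-addition at the ketone-like carbonyl next to C–OMe and not at the vinylogous ester carbonyl; the new carbinol centre is racemic and is destroyed in step 3.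

**Step 3**
Reactants: 6 4-hydroxy-3-methoxy-2-methyl-4-(4-phenylbut-1-en-2-yl)cyclobut-2-en-1-one
Product: 10 1,3,4-trimethoxy-2-methyl-5-(2-phenylethyl)benzene, via dienylketene 7 (not isolated), via cyclohexadienone 8 (not isolated), via hydroquinone 9 (not isolated)
Conditions: PhMe, 110 °C, Ar; then MeI, K2CO3, acetone, 50 °C
Reagents that add atoms: iodomethane, CI
Why: Thermal 4π ring opening, 6π closure and enolisation (Moore–Liebeskind ring expansion) should give the hydroquinone with the ring B substitution pattern fixed, and Williamson methylation protects both phenols for the organometallic steps.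

**Step 4**
Reactants: 10 1,3,4-trimethoxy-2-methyl-5-(2-phenylethyl)benzene
Product: 11 1-iodo-2,4,5-trimethoxy-3-methyl-6-(2-phenylethyl)benzene
Conditions: NIS, TFA (cat.), MeCN, rt
Reagents that add atoms: N-iodosuccinimide, O=C1CCC(=O)N1I
Why: Electrophilic aromatic iodination should occur at the single free position of the trialkoxyarene, which is ortho and para to methoxy groups, the phenyl ring being far less nucleophilic.

**Step 5**
Reactants: 12 3-(2-methoxyphenyl)propanal
Product: 13 1-(but-3-yn-1-yl)-2-methoxybenzene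
Conditions: dimethyl (1-diazo-2-oxopropyl)phosphonate, K2CO3, MeOH, 0 °C to rt
Reagents that add atoms: dimethyl (1-diazo-2-oxopropyl)phosphonate, CC(=O)C(=[N+]=[N-])P(=O)(OC)OC
Why: Ohira–Bestmann (Seyferth–Gilbert) homologation converts an aliphatic aldehyde into the terminal alkyne under mild base.

**Step 6**
Reactants: 11 1-iodo-2,4,5-trimethoxy-3-methyl-6-(2-phenylethyl)benzene; 13 1-(but-3-yn-1-yl)-2-methoxybenzene
Product: 14 1-[4-(2-methoxyphenyl)but-1-yn-1-yl]-2,4,5-trimethoxy-3-methyl-6-(2-phenylethyl)benzene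
Conditions: PdCl2(PPh3)2 (cat.), CuI (cat.), Et3N/DMF, 70 °C
Reagents that add atoms: none
Why: Sonogashira coupling should succeed because the sp-carbon partner is small enough to reach the di-ortho-substituted aryl iodide; this bond later becomes the biaryl axis.

**Step 7**
Reactants: 14 1-[4-(2-methoxyphenyl)but-1-yn-1-yl]-2,4,5-trimethoxy-3-methyl-6-(2-phenylethyl)benzene
Product: 16 1-[(1E)-2-iodo-4-(2-methoxyphenyl)but-1-en-1-yl]-2,4,5-trimethoxy-3-methyl-6-(2-phenylethyl)benzene, via alkenylzirconocene 15 (not isolated)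
Conditions: Cp2Zr(H)Cl, THF, 50 °C; then I2, THF, 0 °C
Reagents that add atoms: iodine, II
Why: syn-Hydrozirconation should place Zr on the alkyne carbon remote from the bulky hexasubstituted aryl group, and iodinolysis with retention then gives the E iodide, whose geometry follows from the syn addition.

**Step 8**
Reactants: 16 1-[(1E)-2-iodo-4-(2-methoxyphenyl)but-1-en-1-yl]-2,4,5-trimethoxy-3-methyl-6-(2-phenylethyl)benzene; 3 3-methoxy-4-methylcyclobut-3-ene-1,2-dione
Product: 18 4-hydroxy-3-methoxy-4-{(1E)-4-(2-methoxyphenyl)-1-[2,4,5-trimethoxy-3-methyl-6-(2-phenylethyl)phenyl]but-1-en-2-yl}-2-methylcyclobut-2-en-1-one (racemic), via vinyllithium 17 (not isolated)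
Conditions: 16, t-BuLi (2 equiv), THF, −78 °C; then 3, −78 °C; aq. NH4Cl
Reagents that add atoms: none
Why: I/Li exchange with retention of alkene geometry, then 1,2-addition to the more electrophilic carbonyl of 3 as in step 2, should give the adduct; the carbinol centre is racemic and is destroyed in step 9.

**Step 9**
Reactants: 18 4-hydroxy-3-methoxy-4-{(1E)-4-(2-methoxyphenyl)-1-[2,4,5-trimethoxy-3-methyl-6-(2-phenylethyl)phenyl]but-1-en-2-yl}-2-methylcyclobut-2-en-1-one
Product: 21 2-methoxy-6-[2-(2-methoxyphenyl)ethyl]-3-methyl-5-[2,4,5-trimethoxy-3-methyl-6-(2-phenylethyl)phenyl]benzene-1,4-diol, via dienylketene 19 (not isolated), via cyclohexadienone 20 (not isolated)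
Conditions: p-xylene (degassed, dilute), 140 °C, Ar
Reagents that add atoms: none
Why: Heating should open the cyclobutenone by conrotatory 4π electrocyclic cleavage of the C(=O)–C(OH) bond, the donor hydroxyl turning outward and the alkenyl group inward, to give dienylketene 19; a thermally allowed disrotatory 6π electrocyclisation between the ketene carbon and the styrenyl CH then closes six-membered ring A (electrocyclic mode of closure), and dienone 20 enolises to hydroquinone 21. The closest known reaction type is the Moore–Liebeskind thermal ring expansion of 4-alkenyl-4-hydroxycyclobutenones to hydroquinones. The only new sp3 centre, the ring CH bearing ring B in 20, is erased on aromatisation, and the biaryl axis, which has no descriptor in the target, forms without control. The step needs torquoselectivity (alkenyl inward), secured by the 4-hydroxyl, and a fixed placement of OMe/CH3 against arylethyl/ring B, secured in step 8 by addition at the carbonyl next to C–OMe. The E geometry from step 7 puts the bulky ring B on the outside of the closing triene, with only H pointing inward. The tetra-ortho-substituted aryl–aryl bond is not made in this step: it enters as the styrene C–C bond and ring A is grown around it.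

**Step 10**
Reactants: 21 2-methoxy-6-[2-(2-methoxyphenyl)ethyl]-3-methyl-5-[2,4,5-trimethoxy-3-methyl-6-(2-phenylethyl)phenyl]benzene-1,4-diol
Product: 23 2-methoxy-5-[4-methoxy-5-methyl-3,6-dioxo-2-(2-phenylethyl)cyclohexa-1,4-dien-1-yl]-6-[2-(2-methoxyphenyl)ethyl]-3-methylcyclohexa-2,5-diene-1,4-dione, via monoquinone 22 (not isolated)
Conditions: (NH4)2Ce(NO3)6 (4–5 equiv), MeCN/H2O, 0 °C
Reagents that add atoms: water, O
Why: Tetravalent cerium should oxidise hydroquinone ring A to the quinone and oxidatively demethylate the para-dimethoxy pair of ring B (quinone oxygens from water), while the monomethoxyphenyl ring is too electron-poor to react.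

**Step 11**
Reactants: 23 2-methoxy-5-[4-methoxy-5-methyl-3,6-dioxo-2-(2-phenylethyl)cyclohexa-1,4-dien-1-yl]-6-[2-(2-methoxyphenyl)ethyl]-3-methylcyclohexa-2,5-diene-1,4-dione
Product: 24 2-hydroxy-5-[4-hydroxy-5-methyl-3,6-dioxo-2-(2-phenylethyl)cyclohexa-1,4-dien-1-yl]-6-[2-(2-methoxyphenyl)ethyl]-3-methylcyclohexa-2,5-diene-1,4-dione (CNP0202346.0)
Conditions: NaOH (aq), MeOH/THF, rt, Ar; then HCl (aq)
Reagents that add atoms: sodium hydroxide, [Na+].[OH-]
Why: Addition–elimination of hydroxide at the two vinylogous ester carbons (saponification of methoxyquinones) should release both hydroxyquinones, while the aryl methyl ether is inert.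

**Compound list**

1 | dimethyl squarate (3,4-dimethoxycyclobut-3-ene-1,2-dione) | COC1=C(OC)C(=O)C1=O | starting material
2 | 4-hydroxy-2,3-dimethoxy-4-methylcyclobut-2-en-1-one (racemic) | COC1=C(OC)C(C)(O)C1=O | intermediate
3 | 3-methoxy-4-methylcyclobut-3-ene-1,2-dione | COC1=C(C)C(=O)C1=O | intermediate
4 | 2-bromo-4-phenylbut-1-ene | C=C(Br)CCc1ccccc1 | starting material
5 | (4-phenylbut-1-en-2-yl)lithium | [Li]C(=C)CCc1ccccc1 | intermediate
6 | 4-hydroxy-3-methoxy-2-methyl-4-(4-phenylbut-1-en-2-yl)cyclobut-2-en-1-one (racemic) | COC1=C(C)C(=O)C1(O)C(=C)CCc1ccccc1 | intermediate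
7 | (3Z)-4-hydroxy-3-methoxy-2-methyl-5-methylidene-7-phenylhepta-1,3-dien-1-one (dienylketene) | O=C=C(C)/C(OC)=C(/O)C(=C)CCc1ccccc1 | intermediate
8 | 4-hydroxy-3-methoxy-2-methyl-5-(2-phenylethyl)cyclohexa-2,4-dien-1-one | O=C1CC(CCc2ccccc2)=C(O)C(OC)=C1C | intermediate
9 | 2-methoxy-3-methyl-6-(2-phenylethyl)benzene-1,4-diol | Oc1cc(CCc2ccccc2)c(O)c(OC)c1C | intermediate
10 | 1,3,4-trimethoxy-2-methyl-5-(2-phenylethyl)benzene | COc1cc(CCc2ccccc2)c(OC)c(OC)c1C | intermediate
11 | 1-iodo-2,4,5-trimethoxy-3-methyl-6-(2-phenylethyl)benzene | COc1c(I)c(CCc2ccccc2)c(OC)c(OC)c1C | intermediate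
12 | 3-(2-methoxyphenyl)propanal | COc1ccccc1CCC=O | starting material
13 | 1-(but-3-yn-1-yl)-2-methoxybenzene | COc1ccccc1CCC#C | intermediate
14 | 1-[4-(2-methoxyphenyl)but-1-yn-1-yl]-2,4,5-trimethoxy-3-methyl-6-(2-phenylethyl)benzene | COc1ccccc1CCC#Cc1c(OC)c(C)c(OC)c(OC)c1CCc1ccccc1 | intermediate
15 | chlorobis(cyclopentadienyl){(1E)-4-(2-methoxyphenyl)-1-[2,4,5-trimethoxy-3-methyl-6-(2-phenylethyl)phenyl]but-1-en-2-yl}zirconium | COc1ccccc1CC/C(=C\c1c(OC)c(C)c(OC)c(OC)c1CCc1ccccc1)[Zr](Cl)(C1C=CC=C1)C1C=CC=C1 | intermediate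
16 | 1-[(1E)-2-iodo-4-(2-methoxyphenyl)but-1-en-1-yl]-2,4,5-trimethoxy-3-methyl-6-(2-phenylethyl)benzene | COc1ccccc1CC/C(I)=C\c1c(OC)c(C)c(OC)c(OC)c1CCc1ccccc1 | intermediate
17 | {(1Z)-4-(2-methoxyphenyl)-1-[2,4,5-trimethoxy-3-methyl-6-(2-phenylethyl)phenyl]but-1-en-2-yl}lithium (Li trans to ring B) | COc1ccccc1CC/C([Li])=C\c1c(OC)c(C)c(OC)c(OC)c1CCc1ccccc1 | intermediate
18 | 4-hydroxy-3-methoxy-4-{(1E)-4-(2-methoxyphenyl)-1-[2,4,5-trimethoxy-3-methyl-6-(2-phenylethyl)phenyl]but-1-en-2-yl}-2-methylcyclobut-2-en-1-one (racemic) | COc1ccccc1CC/C(=C\c1c(OC)c(C)c(OC)c(OC)c1CCc1ccccc1)C1(O)C(OC)=C(C)C1=O | intermediate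
19 | dienylketene from 18: (3Z,5E)-4-hydroxy-3-methoxy-5-[2-(2-methoxyphenyl)ethyl]-2-methyl-6-[2,4,5-trimethoxy-3-methyl-6-(2-phenylethyl)phenyl]hexa-1,3,5-trien-1-one | O=C=C(C)/C(OC)=C(/O)\C(CCc1ccccc1OC)=C\c1c(OC)c(C)c(OC)c(OC)c1CCc1ccccc1 | intermediate
20 | 4-hydroxy-3-methoxy-5-[2-(2-methoxyphenyl)ethyl]-2-methyl-6-[2,4,5-trimethoxy-3-methyl-6-(2-phenylethyl)phenyl]cyclohexa-2,4-dien-1-one (racemic) | O=C1C(C)=C(OC)C(O)=C(CCc2ccccc2OC)C1c1c(OC)c(C)c(OC)c(OC)c1CCc1ccccc1 | intermediate
21 | 2-methoxy-6-[2-(2-methoxyphenyl)ethyl]-3-methyl-5-[2,4,5-trimethoxy-3-methyl-6-(2-phenylethyl)phenyl]benzene-1,4-diol | Cc1c(O)c(-c2c(OC)c(C)c(OC)c(OC)c2CCc2ccccc2)c(CCc2ccccc2OC)c(O)c1OC | intermediate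
22 | 2-methoxy-6-[2-(2-methoxyphenyl)ethyl]-3-methyl-5-[2,4,5-trimethoxy-3-methyl-6-(2-phenylethyl)phenyl]cyclohexa-2,5-diene-1,4-dione | CC1=C(OC)C(=O)C(CCc2ccccc2OC)=C(c2c(OC)c(C)c(OC)c(OC)c2CCc2ccccc2)C1=O | intermediate
23 | 2-methoxy-5-[4-methoxy-5-methyl-3,6-dioxo-2-(2-phenylethyl)cyclohexa-1,4-dien-1-yl]-6-[2-(2-methoxyphenyl)ethyl]-3-methylcyclohexa-2,5-diene-1,4-dione | CC1=C(OC)C(=O)C(CCc2ccccc2OC)=C(C2=C(CCc3ccccc3)C(=O)C(OC)=C(C)C2=O)C1=O | intermediate
24 | 2-hydroxy-5-[4-hydroxy-5-methyl-3,6-dioxo-2-(2-phenylethyl)cyclohexa-1,4-dien-1-yl]-6-[2-(2-methoxyphenyl)ethyl]-3-methylcyclohexa-2,5-diene-1,4-dione | COc1ccccc1CCC1=C(C2=C(CCc3ccccc3)C(=O)C(O)=C(C)C2=O)C(=O)C(C)=C(O)C1=O | target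

**Totals**

Total step count: 11. Longest linear sequence: 10 steps (steps 1, 2, 3, 4, 6, 7, 8, 9, 10, 11).

**Steps most likely to fail**

Step 9. The 6π closure may be retarded at the alkene terminus that carries the twisted hexasubstituted aryl group. The reversibly formed ketene would then be drained by dimerisation or by intermolecular capture through the tertiary hydroxyl. The fallback forms the aryl–aryl bond by arylation of a preformed ring A quinone. It sets out from 3 and 10 and comes back at 21. 2-Methoxybenzylmagnesium chloride and 2,3-dibromopropene (THF, 0 °C) should give 2-bromo-4-(2-methoxyphenyl)but-1-ene F1. Br/Li exchange (t-BuLi, −78 °C) and addition to 3 should give 4-hydroxy-3-methoxy-4-[4-(2-methoxyphenyl)but-1-en-2-yl]-2-methylcyclobut-2-en-1-one F2. Thermolysis (PhMe, 110 °C) should give 2-methoxy-6-[2-(2-methoxyphenyl)ethyl]-3-methylbenzene-1,4-diol F3. Oxidation with Ag2O should give 2-methoxy-6-[2-(2-methoxyphenyl)ethyl]-3-methylcyclohexa-2,5-diene-1,4-dione F4. Acid-promoted conjugate arylation (BF3·OEt2 or TFA, CH2Cl2) of F4 at its only unsubstituted ring carbon by arene 10, through its only free position, should then give 21.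

Step 7. Regiocontrol of the Zr–H addition may be lost through methoxy-assisted delivery of zirconium to the aryl-bearing carbon, or the addition to the shielded alkyne may stay incomplete. The fallback relies on electronic control of a copper–boron addition in place of steric control. It sets out from 14 and comes back at 16. Borylcupration and protonation (CuCl/NaOt-Bu/PPh3 cat., B2pin2, MeOH, THF) place copper on the aryl-bearing carbon and boron on the remote one. This should give 2-{(1Z)-4-(2-methoxyphenyl)-1-[2,4,5-trimethoxy-3-methyl-6-(2-phenylethyl)phenyl]but-1-en-2-yl}-4,4,5,5-tetramethyl-1,3,2-dioxaborolane F5. Iododeboronation with retention (NaOH, I2, THF/H2O, 0 °C) should then give 16.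

Step 6. Oxidative addition of zerovalent palladium into the di-ortho-substituted, electron-rich C–I bond may be slow, so that copper-mediated homocoupling of alkyne 13 becomes the faster channel. The fallback builds the alkyne by carbonyl addition and rearrangement. It sets out from 11 and 12 and comes back at 14. I/Li exchange on 11 (t-BuLi, THF, −78 °C) and addition to aldehyde 12 should give 3-(2-methoxyphenyl)-1-[2,4,5-trimethoxy-3-methyl-6-(2-phenylethyl)phenyl]propan-1-ol F6. Oxidation with Dess–Martin periodinane should give 3-(2-methoxyphenyl)-1-[2,4,5-trimethoxy-3-methyl-6-(2-phenylethyl)phenyl]propan-1-one F7. Lithiated trimethylsilyldiazomethane (THF, −78 °C to rt; Colvin rearrangement through an alkylidene carbene with 1,2-aryl shift) should convert F7 into 14.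

**Further compounds**

F1 | step 9 | 2-bromo-4-(2-methoxyphenyl)but-1-ene | C=C(Br)CCc1ccccc1OC
F2 | step 9 | 4-hydroxy-3-methoxy-4-[4-(2-methoxyphenyl)but-1-en-2-yl]-2-methylcyclobut-2-en-1-one (racemic) | COC1=C(C)C(=O)C1(O)C(=C)CCc1ccccc1OC
F3 | step 9 | 2-methoxy-6-[2-(2-methoxyphenyl)ethyl]-3-methylbenzene-1,4-diol | COc1ccccc1CCc1cc(O)c(C)c(OC)c1O
F4 | step 9 | 2-methoxy-6-[2-(2-methoxyphenyl)ethyl]-3-methylcyclohexa-2,5-diene-1,4-dione | COC1=C(C)C(=O)C=C(CCc2ccccc2OC)C1=O
F5 | step 7 | 2-{(1Z)-4-(2-methoxyphenyl)-1-[2,4,5-trimethoxy-3-methyl-6-(2-phenylethyl)phenyl]but-1-en-2-yl}-4,4,5,5-tetramethyl-1,3,2-dioxaborolane | COc1ccccc1CC/C(B1OC(C)(C)C(C)(C)O1)=C\c1c(OC)c(C)c(OC)c(OC)c1CCc1ccccc1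
F6 | step 6 | 3-(2-methoxyphenyl)-1-[2,4,5-trimethoxy-3-methyl-6-(2-phenylethyl)phenyl]propan-1-ol (racemic) | COc1ccccc1CCC(O)c1c(OC)c(C)c(OC)c(OC)c1CCc1ccccc1
F7 | step 6 | 3-(2-methoxyphenyl)-1-[2,4,5-trimethoxy-3-methyl-6-(2-phenylethyl)phenyl]propan-1-one | COc1ccccc1CCC(=O)c1c(OC)c(C)c(OC)c(OC)c1CCc1ccccc1
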